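In a one-step world every mole of substrate that leaves turns up as product, so two entries would close the books. You are following maple, and with partner at 1.50 equiv, substrate is the limiting reagent.

common to all: initiator 5 mol%

|  | substrate | partner | temperature | remark | time |
|---|---|---|---|---|---|
| maple | 1 M | 1.5 equiv | 25 °C | the very flask that is asked about, followed so far |  |
| elm | 1 M | 1.5 equiv | 10 °C | run made earlier |  |
| flask | 1.0 M | 1.50 equiv | 25 °C |  | 25 min |

- maple (time / min: product / %, substrate / %): 1.50: 26.8, 66.2; 4.00: 51.7, 34.7; 8.00: 68.2, 13.6; 20.0: 78.0, 2.7
- elm (time / min: product / %, substrate / %): 3.00: 9.6, 88.0; 8.00: 23.5, 70.6; 15.0: 37.9, 52.8; 40.0: 64.2, 19.1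

(standard deviation of a reading: 0.3 percentage points)

* product, in percent of the substrate first charged, at 25 min
* the option that brings most further product ("none" if no option brings more than 2 percentage points) (autumn / midnight / noon / none)
* product present, with what was taken out counted in, in percent of the substrate first charged, after autumn
* product present, with what was taken out counted in, in percent of the substrate first charged, after midnight

- autumn: at 25 min take out 90% of the product then present, then wait 8.0 min
- midnight: change nothing and wait 8.0 min more
- noon: at 25 min raise the temperature by 20 K, then wait 8.0 min

Neither run closes on two entries, so open a third, held, for what is neither substrate nor product. Up to 8.00 min, maple books 78.9% of the substrate consumed as product, and elm, up to 40.0 min, books 79.4%. Between 8.00 min and 20.0 min, though, maple books 89.9% as product, and held grows by 1.1 percentage points. That late share stands above the early one, so I book held as a store that trades with free substrate, not as a sink with a fixed share. At 20.0 min, held stands at 19.3% beside substrate at 2.7%. That gives 7.15, a reading that I call the hold ratio h, held per unit of free substrate. The open balance, what is not yet product, is then 22.0%, and 87.7% of it is held.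

So I put product at 25 min above the 78.0% reading. Autumn touches neither open entry, so I expect it to match midnight, each with a gain under 2 points. From elm to maple the early loss of substrate sped up by a factor of 6.45, and noon adds 20 K, so I commit to noon.

The forecast gives 78.3%, 79% after autumn, 78.5% after midnight and best option none, on the grounds that “a parallel side channel takes a fixed 20%”.

Maple gives 78.8% at 25 min. Autumn reaches 79.7% and midnight 79.7%, a gain of 0.83 points each, while noon gains 5.9 points, so the best option is noon.

    initiator → 2 initiating radical (k = 0.00120 /s, Ea = 98.0 kJ/mol)
    substrate + initiating radical → chain carrier (k = 630 /M/s, Ea = 43.0 kJ/mol)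
    partner + chain carrier → product + initiating radical (k = 210 /M/s, Ea = 44.0 kJ/mol)
    2 initiating radical → ended chains (k = 1.70 × 10⁶ /M/s, Ea = 11.0 kJ/mol)
    substrate ⇌ dormant form (K = 7.50, k = 9.30 × 10⁻⁴ /s, Ea = 86.0 kJ/mol, ΔH = −49.0 kJ/mol)
    (constants at 25 °C)

Held is the dormant form. At 25.0 min, maple books substrate at 1.48% and dormant form at 19.7%, a hold ratio of 13.3, above the reading of 7.15. At 250 min, that ratio in maple is 7.51. The neighbour, the same flask run at 50 °C with amounts and time held, books substrate at 5.01% and dormant form at 8.14% at 25.0 min. Its hold ratio is 1.62, below the reading of 7.15, and its product stands at 86.8%.

Readings and results were computed for substances that don't exist; the scatter is artificial.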